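## Structural features

The target is a heterodimer of two (2S)-flavanones. Unit 1 comprises O1, C2–C4, benzo ring A (5-OH, 7-OMe), pyranone ring C and the 2-aryl ring B (C1'–C6'). Unit 2 comprises O1'', C2''–C4'', benzo ring D (5''-OH, 7''-OH), pyranone ring F and the para-phenylene ring E (C1'''–C6'''). The only link between the units is a diaryl ether: the oxygen on C3' of ring B, which also carries the free 4'-OH, is bonded to C4''' of ring E. The two stereocentres C2 and C2'' are both S and lie nine bonds apart, so neither can direct the other. Each is benzylic and β to a ketone, and epimerises under base through C3–H enolisation and retro-oxa-Michael opening of ring C or ring F to a 2'-hydroxychalcone. Other sensitive features are the electron-rich rings A and D, the benzylic C2–O1 and C2''–O1'' bonds, and five phenols of which only the 7-oxygen of unit 1 is methylated; no late reagent can tell O7 from O7''. The real difficulty is to combine an unsymmetrical diaryl ether with two remote, base-labile, independently configured stereocentres and two differently substituted benzo rings. The key step exploits the fact that the O–C4''' bond between the ring-B oxygen and ring E is the sole connection between two self-contained flavanones. Both halves can therefore be finished and made enantiopure separately and then joined at that bond, as in the presumed biosynthetic phenol coupling of two flavanone monomers.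

## Logic of the disconnections

18 to 17. The four O–benzyl bonds at O5, O4', O5'' and O7'' are cut. One neutral, reductive unmasking removes all four, and the 7-OMe group is carried from the first step, so no phenol differentiation is needed at the end. The forward step must not reduce the C4 and C4'' ketones, must not cleave the benzylic C2–O1 and C2''–O1'' bonds, and must involve no base.

17 to 8 and 16 (key disconnection). The O–C4''' bond is cut, giving 8 (free 3'-OH as nucleophile) and 16 (boron at C4''' as aryl donor). In one sentence: the route is a copper-mediated oxidative O-arylation that joins two complete, enantiopure flavanones, 8 and 16, at the ring-B oxygen. This differs from the obvious plan, which forms the ether between two simple benzaldehydes at the outset and builds both heterocycles afterwards. The cut halves the molecule, and each half carries one stereocentre and its own benzo-ring pattern, so the 7-OMe/7''-OH difference and both configurations are settled before the union. The forward step has to form an aryl–oxygen bond at room temperature without a base strong enough to open ring C or ring F, and needs exactly one free hydroxyl in the two partners.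

8 to 6. The C3'–O bond is traced back to a C3'–CHO bond (aryl aldehyde to phenol by oxygen insertion and formate cleavage). A formyl group is inert during the C2–C1' bond formation and lets a catalogue boronic acid be used. The forward step needs a peracid to attack the aldehyde faster than the C4 ketone.

6 to 4 and 5. The C2–C1' bond is cut. The stereocentre is then created on a flat, achiral chromone under catalyst control, and the reversible chalcone–flavanone manifold is avoided altogether. The forward step needs high facial selectivity and a non-basic medium.

4 to 2 to 1. The O1–C2 and C2–C3 bonds of the chromone are cut back to a methyl ketone, a chelated phenol and a one-carbon formamide acetal, and then the O5–benzyl bond is cut. The forward steps need mono-benzylation of one of two equivalent phenols.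

16 to 15 to 14. The C4'''–B bond is traced back to a C4'''–Br bond, with the pinacol ester as the isolable intermediate. The bromide is inert in the preceding palladium step. The forward steps need borylation and ester cleavage without epimerising C2''.

14 to 12 and 13. The C2''–C1''' bond is cut, using the same enantioselective construction as for 6. The forward step needs the same facial selectivity on a chromone carrying two benzyloxy groups.

12 to 10 to 9. The O1''–C2'' and C2''–C3'' bonds are cut as for 4, and then two O–benzyl bonds, leaving the chelated phenol free for ring closure.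

## Other disconnections considered

Alternative 1: This is the first plan that comes to mind. The cut is made inside both heterocycles (O1–C2 and C2–C3, O1''–C2'' and C2''–C3'') after an early ether bond. Nucleophilic aromatic substitution between two commercial benzaldehydes would give the dialdehyde 4-(benzyloxy)-3-(4-formylphenoxy)benzaldehyde A1. Two Claisen–Schmidt condensations with 2 and 10 would give the bichalcone A2. The forward key step, a twofold base-mediated oxa-Michael closure, would give the stereorandom form of 17, A3. The chosen plan is preferred on three grounds: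
- The two formyl groups of A1 are electronically almost identical, so the two different acetophenones cannot be directed to their own ends without extra masking steps.
- The ring closure is reversible under its own basic conditions, and the centres, nine bonds apart, cannot communicate, so all four stereoisomers of A3 are expected.
- The resulting remote diastereomers would be very hard to separate, and no reliable catalyst-controlled closure of unactivated 2'-hydroxychalcones is available.

Alternative 2: The C2–C1' and C2''–C1''' bonds are cut on a preformed diaryl ether. A linchpin, {4-[2-(benzyloxy)-5-bromophenoxy]phenyl}boronic acid A4, would be added enantioselectively to 12 to give the bromo flavanone A5, which would be borylated to the boronic acid A6. The forward key step would be the second enantioselective conjugate addition, of A6 to 4, giving 17. This uses the same bond type as the chosen plan but in linear form, and is less attractive on three grounds: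
- A6, the most valuable intermediate, would have to be used in excess in a step where protodeboronation competes. In the chosen plan both conjugate additions use cheap catalogue boronic acids.
- The enantiopurity of the two halves could not be upgraded separately before they become remote diastereomers.
- A4 with two differentiated sites needs several steps of its own, so the linear sequence would be longer.

Alternative 3: No skeletal bond is cut; the four C–H bonds at C2, C3, C2'' and C3'' are disconnected. The forward key step would be a double enantioselective conjugate reduction (for example with a chiral ligand-bound CuH catalyst) of the flat, achiral biflavone 7-O-methylochnaflavone A7 to 18, setting both stereocentres in one operation. The chosen plan is preferred on three grounds: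
- A7 needs the same ether and two pyranone constructions plus an oxidation-level detour, so the count is higher.
- The enone of a 5-hydroxyflavone is a chelated vinylogous ester and a poor hydride acceptor.
- Reduction tends to run on to flavan-4-ols, which would need reoxidation in the presence of free phenols.

Key step: step 10

Assumption: the (R)-configured ligand (R)-4-tert-butyl-2-(pyridin-2-yl)-4,5-dihydrooxazole, (R)-t-BuPyOx, is taken to deliver the aryl group to the chromone face that gives the (2S)-flavanone, the mirror image of the sense established for the (S)-ligand with cyclic enones; if the sense were the opposite, the (S)-ligand would be used with no other change.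

## Steps

Step 1
Reactants: 1 1-(2,6-dihydroxy-4-methoxyphenyl)ethan-1-one
Product: 2 1-[2-(benzyloxy)-6-hydroxy-4-methoxyphenyl]ethan-1-one
Conditions: BnBr (1.05 equiv), K2CO3, acetone, reflux
Reagents that add atoms: benzyl bromide BrCc1ccccc1
Why: Williamson O-benzylation; once one of the two equivalent phenols is alkylated, the remaining OH is locked in a hydrogen bond to the acetyl carbonyl and reacts far more slowly, so one equivalent of benzyl bromide should stop at the mono-ether.

Step 2
Reactants: 2 1-[2-(benzyloxy)-6-hydroxy-4-methoxyphenyl]ethan-1-one
Product: 4 5-(benzyloxy)-7-methoxy-4H-chromen-4-one, via enaminone 3 (not isolated)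
Conditions: Me2NCH(OMe)2, toluene, 100 °C; then conc. HCl, CH2Cl2, rt
Reagents that add atoms: N,N-dimethylformamide dimethyl acetal COC(OC)N(C)C
Why: Enaminone route to chromones: condensation of the methyl ketone with the formamide acetal, then acid-promoted addition of the chelated phenol to the enaminone β-carbon and loss of dimethylamine; the acetal carbon becomes C2.

Step 3
Reactants: 4 5-(benzyloxy)-7-methoxy-4H-chromen-4-one; 5 [4-(benzyloxy)-3-formylphenyl]boronic acid
Product: 6 (S)-5-(benzyloxy)-2-[4-(benzyloxy)-3-formylphenyl]-7-methoxychroman-4-one
Conditions: Pd(OCOCF3)2 (5 mol%), (R)-t-BuPyOx (6 mol%), NH4PF6 (30 mol%), H2O (5 equiv), ClCH2CH2Cl, 60 °C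
Reagents that add atoms: none
Why: Catalytic enantioselective conjugate addition of an arylboronic acid to a chromone under cationic divalent palladium/pyridine-oxazoline catalysis: transmetalation, enantio-determining syn carbopalladation of C2=C3 with the aryl group going to C2, then protonolysis of the palladium enolate by water; the tert-butyl group of the ligand blocks one enone face and so sets C2 as S, and the weakly acidic medium allows neither ring opening nor attack on the formyl group.

Step 4
Reactants: 6 (S)-5-(benzyloxy)-2-[4-(benzyloxy)-3-formylphenyl]-7-methoxychroman-4-one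
Product: 8 (S)-5-(benzyloxy)-2-[4-(benzyloxy)-3-hydroxyphenyl]-7-methoxychroman-4-one, via aryl formate 7 (not isolated)
Conditions: mCPBA, CH2Cl2, 0 °C to rt; then HCl, MeOH, rt
Reagents that add atoms: 3-chloroperoxybenzoic acid OOC(=O)c1cccc(Cl)c1
Why: Dakin-type Baeyer–Villiger oxidation: the electron-rich ortho-benzyloxyaryl group migrates in the peracid adduct of the aldehyde, which forms much faster than that of the hindered, vinylogous-ester-like C4 ketone; acid methanolysis of the labile aryl formate then frees the 3'-OH without base, so C2 is not touched.

Step 5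
Reactants: 9 1-(2,4,6-trihydroxyphenyl)ethan-1-one
Product: 10 1-[2,4-bis(benzyloxy)-6-hydroxyphenyl]ethan-1-one
Conditions: BnBr (2.1 equiv), K2CO3, DMF, rt to 50 °C
Reagents that add atoms: benzyl bromide BrCc1ccccc1
Why: Twofold Williamson benzylation at the para OH and at one ortho OH; the last ortho OH stays chelated to the acetyl carbonyl and is kept for the ring closure.

Step 6
Reactants: 10 1-[2,4-bis(benzyloxy)-6-hydroxyphenyl]ethan-1-one
Product: 12 5,7-bis(benzyloxy)-4H-chromen-4-one, via enaminone 11 (not isolated)
Conditions: Me2NCH(OMe)2, toluene, 100 °C; then conc. HCl, CH2Cl2, rt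
Reagents that add atoms: N,N-dimethylformamide dimethyl acetal COC(OC)N(C)C
Why: Same enaminone condensation and acid-promoted addition–elimination ring closure as in step 2; the acetal carbon becomes C2''.

Step 7
Reactants: 12 5,7-bis(benzyloxy)-4H-chromen-4-one; 13 (4-bromophenyl)boronic acid
Product: 14 (S)-5,7-bis(benzyloxy)-2-(4-bromophenyl)chroman-4-one
Conditions: Pd(OCOCF3)2 (5 mol%), (R)-t-BuPyOx (6 mol%), NH4PF6 (30 mol%), H2O (5 equiv), ClCH2CH2Cl, 60 °C
Reagents that add atoms: none
Why: Same enantioselective conjugate arylation as in step 3, the ligand setting C2'' as S; the C–Br bond is inert because palladium stays in the divalent state throughout the cycle, and the crystalline bromide should allow the enantiopurity to be raised by recrystallisation before the union.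

Step 8
Reactants: 14 (S)-5,7-bis(benzyloxy)-2-(4-bromophenyl)chroman-4-one
Product: 15 (S)-5,7-bis(benzyloxy)-2-[4-(4,4,5,5-tetramethyl-1,3,2-dioxaborolan-2-yl)phenyl]chroman-4-one
Conditions: B2pin2, PdCl2(dppf) (5 mol%), KOAc, 1,4-dioxane, 80 °C
Reagents that add atoms: bis(pinacolato)diboron CC1(C)OB(OC1(C)C)B1OC(C)(C)C(C)(C)O1
Why: Miyaura borylation: oxidative addition of the C–Br bond to zerovalent palladium, acetate-assisted transmetalation with the diboron reagent and reductive elimination; suspended KOAc in an aprotic solvent is too weak a base to enolise C3''–H at a useful rate, so C2'' should be retained.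

Step 9
Reactants: 15 (S)-5,7-bis(benzyloxy)-2-[4-(4,4,5,5-tetramethyl-1,3,2-dioxaborolan-2-yl)phenyl]chroman-4-one
Product: 16 {4-[(S)-5,7-bis(benzyloxy)-4-oxochroman-2-yl]phenyl}boronic acid
Conditions: NaIO4, NH4OAc, acetone/H2O, rt
Reagents that add atoms: water O
Why: Oxidative cleavage of the pinacol that is in hydrolytic equilibrium with the boronate pulls the ester over to the free boronic acid under buffered, near-neutral conditions that leave the flavanone and its stereocentre alone.

Step 10
Reactants: 8 (S)-5-(benzyloxy)-2-[4-(benzyloxy)-3-hydroxyphenyl]-7-methoxychroman-4-one; 16 {4-[(S)-5,7-bis(benzyloxy)-4-oxochroman-2-yl]phenyl}boronic acid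
Product: 17 (S)-5-(benzyloxy)-2-[4-(benzyloxy)-3-{4-[(S)-5,7-bis(benzyloxy)-4-oxochroman-2-yl]phenoxy}phenyl]-7-methoxychroman-4-one
Conditions: Cu(OAc)2 (1.5 equiv), pyridine, 4 Å MS, CH2Cl2, air, rt
Reagents that add atoms: none
Why: Copper-mediated oxidative O-arylation of a phenol with an arylboronic acid (Chan–Lam coupling), the closest known reaction type, here applied to two complete flavanones: the aryl group of 16 passes from boron to divalent copper, the phenoxide of 8 binds the same copper centre, oxidation by a second divalent copper or by O2 gives an aryl(aryloxy) trivalent copper species, and reductive elimination forms the O–C4''' bond while O2 returns copper to the divalent state. No ring is closed and no stereocentre is created: C2 and C2'' arrive as S from steps 3 and 7, so two enantiopure halves are joined and the minor enantiomer of either half can only end up as a minor diastereomer. Chemoselectivity is secured by the substrates, since the 3'-OH of 8 is the only free hydroxyl in either partner and the boron of 16 sits on the unhindered para position of ring E, which leaves the steric burden (the ortho benzyloxy group) on the phenol, the partner that tolerates it better in this coupling. Configurational integrity is secured by room temperature and by pyridine, a base too weak to enolise C3–H or C3''–H, so the retro-oxa-Michael opening of rings C and F that a hot, carbonate-mediated Ullmann coupling would invite should not occur. Molecular sieves suppress hydroxylation and protodeboronation of 16, which is used in excess. The gain is large: the ring B–O–ring E connectivity, the 7-OMe/7''-OH difference and both stereocentres are all settled in the one bond-forming event that completes the skeleton.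

Step 11
Reactants: 17 (S)-5-(benzyloxy)-2-[4-(benzyloxy)-3-{4-[(S)-5,7-bis(benzyloxy)-4-oxochroman-2-yl]phenoxy}phenyl]-7-methoxychroman-4-one
Product: 18 7-O-methyltetrahydroochnaflavone, (2S,2''S)
Conditions: H2 (1 atm), Pd/C, EtOAc/MeOH, rt
Reagents that add atoms: none
Why: Hydrogenolysis of the four benzyl ethers over palladium on carbon under neutral conditions; the diaryl ether, the methyl ether and the two chelated aryl ketones should be inert at 1 atm and room temperature, and no base is present to open ring C or ring F, so both S centres are kept.

## Compound list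

1 | 1-(2,6-dihydroxy-4-methoxyphenyl)ethan-1-one | CC(=O)c1c(O)cc(OC)cc1O | starting material
2 | 1-[2-(benzyloxy)-6-hydroxy-4-methoxyphenyl]ethan-1-one | CC(=O)c1c(O)cc(OC)cc1OCc1ccccc1 | intermediate
3 | (E)-1-[2-(benzyloxy)-6-hydroxy-4-methoxyphenyl]-3-(dimethylamino)prop-2-en-1-one | CN(C)/C=C/C(=O)c1c(O)cc(OC)cc1OCc1ccccc1 | intermediate
4 | 5-(benzyloxy)-7-methoxy-4H-chromen-4-one | COc1cc(OCc2ccccc2)c2c(c1)occc2=O | intermediate
5 | [4-(benzyloxy)-3-formylphenyl]boronic acid | O=Cc1cc(B(O)O)ccc1OCc1ccccc1 | starting material
6 | (S)-5-(benzyloxy)-2-[4-(benzyloxy)-3-formylphenyl]-7-methoxychroman-4-one | COc1cc(OCc3ccccc3)c2c(c1)O[C@H](c1ccc(OCc3ccccc3)c(C=O)c1)CC2=O | intermediate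
7 | 2-(benzyloxy)-5-[(S)-5-(benzyloxy)-7-methoxy-4-oxochroman-2-yl]phenyl formate | COc1cc(OCc3ccccc3)c2c(c1)O[C@H](c1ccc(OCc3ccccc3)c(OC=O)c1)CC2=O | intermediate
8 | (S)-5-(benzyloxy)-2-[4-(benzyloxy)-3-hydroxyphenyl]-7-methoxychroman-4-one | COc1cc(OCc3ccccc3)c2c(c1)O[C@H](c1ccc(OCc3ccccc3)c(O)c1)CC2=O | intermediate
9 | 1-(2,4,6-trihydroxyphenyl)ethan-1-one | CC(=O)c1c(O)cc(O)cc1O | starting material
10 | 1-[2,4-bis(benzyloxy)-6-hydroxyphenyl]ethan-1-one | CC(=O)c1c(O)cc(OCc2ccccc2)cc1OCc1ccccc1 | intermediate
11 | (E)-1-[2,4-bis(benzyloxy)-6-hydroxyphenyl]-3-(dimethylamino)prop-2-en-1-one | CN(C)/C=C/C(=O)c1c(O)cc(OCc2ccccc2)cc1OCc1ccccc1 | intermediate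
12 | 5,7-bis(benzyloxy)-4H-chromen-4-one | O=c1ccoc2cc(OCc3ccccc3)cc(OCc3ccccc3)c12 | intermediate
13 | (4-bromophenyl)boronic acid | OB(O)c1ccc(Br)cc1 | starting material
14 | (S)-5,7-bis(benzyloxy)-2-(4-bromophenyl)chroman-4-one | Brc1ccc([C@@H]2CC(=O)c3c(OCc4ccccc4)cc(OCc4ccccc4)cc3O2)cc1 | intermediate
15 | (S)-5,7-bis(benzyloxy)-2-[4-(4,4,5,5-tetramethyl-1,3,2-dioxaborolan-2-yl)phenyl]chroman-4-one | CC1(C)OB(c2ccc([C@@H]3CC(=O)c4c(OCc5ccccc5)cc(OCc5ccccc5)cc4O3)cc2)OC1(C)C | intermediate
16 | {4-[(S)-5,7-bis(benzyloxy)-4-oxochroman-2-yl]phenyl}boronic acid | OB(O)c1ccc([C@@H]2CC(=O)c3c(OCc4ccccc4)cc(OCc4ccccc4)cc3O2)cc1 | intermediate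
17 | (S)-5-(benzyloxy)-2-[4-(benzyloxy)-3-{4-[(S)-5,7-bis(benzyloxy)-4-oxochroman-2-yl]phenoxy}phenyl]-7-methoxychroman-4-one | COc1cc(OCc6ccccc6)c2c(c1)O[C@H](c1ccc(OCc6ccccc6)c(Oc3ccc([C@@H]4CC(=O)c5c(OCc6ccccc6)cc(OCc6ccccc6)cc5O4)cc3)c1)CC2=O | intermediate
18 | 7-O-methyltetrahydroochnaflavone, (2S,2''S) | COc1cc(O)c2c(c1)O[C@H](c1ccc(O)c(Oc3ccc([C@@H]4CC(=O)c5c(O)cc(O)cc5O4)cc3)c1)CC2=O | target

## Step count and least certain steps

Total step count: 11. Longest linear sequence: 7 steps (steps 5, 6, 7, 8, 9, 10, 11, starting from 9); the other branch (steps 1 to 4) joins at step 10.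

Step 10 (key step). The most likely failures are:
- slow aryl transfer from boron to copper with two large partners, so that protodeboronation and oxidative hydroxylation of the boronic acid outrun the cross-coupling;
- shielding of the phenoxide by the neighbouring benzyloxy group;
- slow epimerisation through ring opening if the reaction has to run for days.

Fallback, setting out from 8 and returning at 17: the ether bond would be made with a small, cheap aryl donor, and ring F built afterwards by carbon–carbon bond formation. 8 would be O-arylated under the same copper conditions with a large excess of 13 to give (S)-5-(benzyloxy)-2-[4-(benzyloxy)-3-(4-bromophenoxy)phenyl]-7-methoxychroman-4-one F1. Borylation as in step 8 would give the pinacol boronate (S)-5-(benzyloxy)-2-{4-(benzyloxy)-3-[4-(4,4,5,5-tetramethyl-1,3,2-dioxaborolan-2-yl)phenoxy]phenyl}-7-methoxychroman-4-one F2. Periodate cleavage as in step 9 would give (4-{2-(benzyloxy)-5-[(S)-5-(benzyloxy)-7-methoxy-4-oxochroman-2-yl]phenoxy}phenyl)boronic acid F3. Enantioselective conjugate addition of F3 to 12 under the conditions of step 7 would then give 17.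

Step 7 (the same risk applies in kind to step 3). The chromone is a doubly oxygen-donor-substituted vinylogous ester, so carbopalladation may be slow, protodeboronation of the boronic acid may win, and facial selectivity may fall short.

Fallback, setting out from 10 and returning at 14: the heterocycle would be closed through the O1''–C2'' bond instead. Claisen–Schmidt condensation of 10 with 4-bromobenzaldehyde (KOH, EtOH) would give the chalcone (E)-1-[2,4-bis(benzyloxy)-6-hydroxyphenyl]-3-(4-bromophenyl)prop-2-en-1-one F4. Oxa-Michael closure with NaOAc in refluxing EtOH would give racemic 5,7-bis(benzyloxy)-2-(4-bromophenyl)chroman-4-one F5. Separation on a chiral stationary phase would give 14, and the unwanted (R)-5,7-bis(benzyloxy)-2-(4-bromophenyl)chroman-4-one F6 would be returned to F5 by the same NaOAc treatment.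

Step 4. The peracid may over-oxidise, either by oxygen insertion at the C4 ketone (whose migrating group would be the very electron-rich ring A) or by hydroxylation of ring A at C6 or C8.

Fallback, setting out from 4 and returning at 8: the 3'-oxygen would be carried in from the start instead of being made by oxidation.
- Commercial 2-(benzyloxy)phenol would be silylated (triisopropylsilyl chloride, imidazole, DMF) to [2-(benzyloxy)phenoxy]triisopropylsilane F7.
- Bromination para to the more strongly donating benzyloxy group (NBS, MeCN) would give [2-(benzyloxy)-5-bromophenoxy]triisopropylsilane F8.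
- Bromine–lithium exchange and borate quench (n-BuLi, B(OiPr)3, THF, −78 °C, then aqueous NH4Cl) would give {4-(benzyloxy)-3-[(triisopropylsilyl)oxy]phenyl}boronic acid F9.
- Conjugate addition of F9 to 4 under the conditions of step 3 would give (S)-5-(benzyloxy)-2-{4-(benzyloxy)-3-[(triisopropylsilyl)oxy]phenyl}-7-methoxychroman-4-one F10.
- Buffered fluoride (tetrabutylammonium fluoride, AcOH, THF, 0 °C) would release 8.

Step 8. Hot acetate may cause partial epimerisation at C2'' through retro-oxa-Michael opening, and reductive loss of bromine or protodeboronation may lower the return.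

Fallback, setting out from 12 and returning at 16: the boron would be carried through the carbon–carbon bond formation instead of being installed afterwards. An excess of benzene-1,4-diboronic acid would be added to 12 under the conditions of step 7, so that one boron is consumed in the conjugate addition and the other remains as the boronic acid of 16. No base is involved, and no compound outside the list is made (F0).

## Further compounds

F1 | step 10 | (S)-5-(benzyloxy)-2-[4-(benzyloxy)-3-(4-bromophenoxy)phenyl]-7-methoxychroman-4-one | COc1cc(OCc3ccccc3)c2c(c1)O[C@H](c1ccc(OCc3ccccc3)c(Oc3ccc(Br)cc3)c1)CC2=O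
F2 | step 10 | (S)-5-(benzyloxy)-2-{4-(benzyloxy)-3-[4-(4,4,5,5-tetramethyl-1,3,2-dioxaborolan-2-yl)phenoxy]phenyl}-7-methoxychroman-4-one | COc1cc(OCc3ccccc3)c2c(c1)O[C@H](c1ccc(OCc3ccccc3)c(Oc3ccc(B4OC(C)(C)C(C)(C)O4)cc3)c1)CC2=O
F3 | step 10 | (4-{2-(benzyloxy)-5-[(S)-5-(benzyloxy)-7-methoxy-4-oxochroman-2-yl]phenoxy}phenyl)boronic acid | COc1cc(OCc3ccccc3)c2c(c1)O[C@H](c1ccc(OCc3ccccc3)c(Oc3ccc(B(O)O)cc3)c1)CC2=O
F4 | step 7 | (E)-1-[2,4-bis(benzyloxy)-6-hydroxyphenyl]-3-(4-bromophenyl)prop-2-en-1-one | O=C(/C=C/c1ccc(Br)cc1)c1c(O)cc(OCc2ccccc2)cc1OCc1ccccc1
F5 | step 7 | racemic 5,7-bis(benzyloxy)-2-(4-bromophenyl)chroman-4-one | Brc1ccc(C2CC(=O)c3c(OCc4ccccc4)cc(OCc4ccccc4)cc3O2)cc1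
F6 | step 7 | (R)-5,7-bis(benzyloxy)-2-(4-bromophenyl)chroman-4-one | Brc1ccc([C@H]2CC(=O)c3c(OCc4ccccc4)cc(OCc4ccccc4)cc3O2)cc1
F7 | step 4 | [2-(benzyloxy)phenoxy]triisopropylsilane | CC(C)[Si](Oc1ccccc1OCc1ccccc1)(C(C)C)C(C)C
F8 | step 4 | [2-(benzyloxy)-5-bromophenoxy]triisopropylsilane | CC(C)[Si](Oc1cc(Br)ccc1OCc1ccccc1)(C(C)C)C(C)C
F9 | step 4 | {4-(benzyloxy)-3-[(triisopropylsilyl)oxy]phenyl}boronic acid | CC(C)[Si](Oc1cc(B(O)O)ccc1OCc1ccccc1)(C(C)C)C(C)C
F10 | step 4 | (S)-5-(benzyloxy)-2-{4-(benzyloxy)-3-[(triisopropylsilyl)oxy]phenyl}-7-methoxychroman-4-one | COc1cc(OCc3ccccc3)c2c(c1)O[C@H](c1ccc(OCc3ccccc3)c(O[Si](C(C)C)(C(C)C)C(C)C)c1)CC2=O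
F0 | step 8 | none | none
A1 | alternative 1 | 4-(benzyloxy)-3-(4-formylphenoxy)benzaldehyde | O=Cc1ccc(Oc2cc(C=O)ccc2OCc2ccccc2)cc1
A2 | alternative 1 | (E)-1-[2-(benzyloxy)-6-hydroxy-4-methoxyphenyl]-3-[4-(benzyloxy)-3-(4-{(E)-3-[2,4-bis(benzyloxy)-6-hydroxyphenyl]-3-oxoprop-1-en-1-yl}phenoxy)phenyl]prop-2-en-1-one | COc1cc(O)c(C(=O)/C=C/c2ccc(OCc3ccccc3)c(Oc3ccc(/C=C/C(=O)c4c(O)cc(OCc5ccccc5)cc4OCc4ccccc4)cc3)c2)c(OCc2ccccc2)c1
A3 | alternative 1 | stereorandom form of 17 (all four stereoisomers) | COc1cc(OCc6ccccc6)c2c(c1)OC(c1ccc(OCc6ccccc6)c(Oc3ccc(C4CC(=O)c5c(OCc6ccccc6)cc(OCc6ccccc6)cc5O4)cc3)c1)CC2=O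
A4 | alternative 2 | {4-[2-(benzyloxy)-5-bromophenoxy]phenyl}boronic acid | OB(O)c1ccc(Oc2cc(Br)ccc2OCc2ccccc2)cc1
A5 | alternative 2 | (S)-5,7-bis(benzyloxy)-2-{4-[2-(benzyloxy)-5-bromophenoxy]phenyl}chroman-4-one | Brc1ccc(OCc2ccccc2)c(Oc2ccc([C@@H]3CC(=O)c4c(OCc5ccccc5)cc(OCc5ccccc5)cc4O3)cc2)c1
A6 | alternative 2 | [4-(benzyloxy)-3-{4-[(S)-5,7-bis(benzyloxy)-4-oxochroman-2-yl]phenoxy}phenyl]boronic acid | OB(O)c1ccc(OCc2ccccc2)c(Oc2ccc([C@@H]3CC(=O)c4c(OCc5ccccc5)cc(OCc5ccccc5)cc4O3)cc2)c1
A7 | alternative 3 | 7-O-methylochnaflavone | COc1cc(O)c2c(c1)oc(-c1ccc(O)c(Oc3ccc(-c4cc(=O)c5c(O)cc(O)cc5o4)cc3)c1)cc2=O
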